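**Retrosynthetic overview**
- The strategy rests on ring C: C3 (enol OH) and C4 (C=O) are adjacent oxygenated carbons, so the 3-hydroxypyran-4-one is treated as the oxidised form of a 3,4-diol, and the last step is a fourfold debenzylation.
- Ring C is the only ring built: the C3–C4 bond is formed by SmI2 pinacol closure of dialdehyde 18 (ring A formyl carbon = C4, side-chain formyl carbon = C3), then oxidised and tautomerised to the flavonol.
- 18 comes from the branched allyl aryl ether 16 by cleavage of its vinyl group; the C8a–O1–C2 ether link of 16 comes from ring A salicylaldehyde 9 and ring B 1-arylallyl carbonate 15.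
- 9 is made from 5-hydroxyvanillin (Dakin-type oxidation, then ortho-formylation); 15 from 3,5-dihydroxy-4-methoxybenzoic acid.

Key step: step 13

Remark: the target is achiral and every stereocentre of the intermediates is erased when ring C is aromatised in step 14, so all chiral intermediates are carried as racemates.

Step 1
Reactants: 1 5-hydroxyvanillin (3,4-dihydroxy-5-methoxybenzaldehyde)
Product: 2 4-(benzyloxy)-3-hydroxy-5-methoxybenzaldehyde
Conditions: BnBr (1.05 equiv), Li2CO3 (1.2 equiv), DMF, 45 °C
Reagents that add atoms: benzyl bromide, BrCc1ccccc1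
Why: Williamson etherification under a weak base: the 4-OH, para to the formyl group, is the most acidic phenol and should be alkylated selectively, leaving the 3-OH free.

Step 2
Reactants: 2 4-(benzyloxy)-3-hydroxy-5-methoxybenzaldehyde
Product: 3 4-(benzyloxy)-3-methoxy-5-(methoxymethoxy)benzaldehyde
Conditions: MOMCl, iPr2NEt, CH2Cl2, 0 °C to rt
Reagents that add atoms: chloromethyl methyl ether, COCCl
Why: Acetal protection (O-alkylation with an α-chloro ether) masks the remaining phenol with a group that can later be removed without touching benzyl ethers.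

Step 3
Reactants: 3 4-(benzyloxy)-3-methoxy-5-(methoxymethoxy)benzaldehyde
Product: 5 4-(benzyloxy)-3-methoxy-5-(methoxymethoxy)phenol, via aryl formate 4 (not isolated)
Conditions: mCPBA, CH2Cl2, rt; then K2CO3 (cat.), MeOH, rt
Reagents that add atoms: 3-chloroperoxybenzoic acid (mCPBA), OOC(=O)c1cccc(Cl)c1
Why: Baeyer–Villiger (Dakin-type) oxidation in which the electron-rich aryl group with its para-alkoxy substituent migrates to oxygen, followed by mild methanolysis of the aryl formate; MOM and benzyl ethers tolerate both stages.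

Step 4
Reactants: 5 4-(benzyloxy)-3-methoxy-5-(methoxymethoxy)phenol
Product: 6 2,5-bis(benzyloxy)-1-methoxy-3-(methoxymethoxy)benzene
Conditions: BnBr, K2CO3, DMF, rt
Reagents that add atoms: benzyl bromide, BrCc1ccccc1
Why: Williamson etherification of the only free phenol installs the benzyl ether that becomes the C5 oxygen substituent of the flavonol.

Step 5
Reactants: 6 2,5-bis(benzyloxy)-1-methoxy-3-(methoxymethoxy)benzene
Product: 7 2,5-bis(benzyloxy)-3-methoxyphenol
Conditions: HCl (cat.), MeOH, 45 °C
Reagents that add atoms: none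
Why: Acid-catalysed transacetalisation to methanol cleaves only the MOM acetal, because aryl benzyl and methyl ethers are stable to dilute methanolic HCl.

Step 6
Reactants: 7 2,5-bis(benzyloxy)-3-methoxyphenol
Product: 9 3,6-bis(benzyloxy)-2-hydroxy-4-methoxybenzaldehyde, via salicyl alcohol 8 (not isolated)
Conditions: MgCl2, Et3N, (CH2O)n, MeCN, reflux; 1 M HCl work-up
Reagents that add atoms: paraformaldehyde (as formaldehyde), C=O
Why: Magnesium-mediated ortho-formylation (Casnati–Skattebøl): the magnesium phenoxide delivers formaldehyde to the single free ortho carbon and the salicyl alcohol is oxidised in the flask by hydride transfer to a second formaldehyde, so the free para position is not attacked.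

Step 7
Reactants: 10 3,5-dihydroxy-4-methoxybenzoic acid
Product: 11 benzyl 3,5-bis(benzyloxy)-4-methoxybenzoate
Conditions: BnBr (3.5 equiv), K2CO3, DMF, 60 °C
Reagents that add atoms: benzyl bromide, BrCc1ccccc1
Why: Exhaustive Williamson and carboxylate alkylation protects both phenols and turns the acid into a reducible ester in one operation.

Step 8
Reactants: 11 benzyl 3,5-bis(benzyloxy)-4-methoxybenzoate
Product: 12 [3,5-bis(benzyloxy)-4-methoxyphenyl]methanol
Conditions: LiAlH4, THF, 0 °C to rt; H2O work-up
Reagents that add atoms: none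
Why: Hydride reduction of the ester to the primary alcohol; aryl ethers are inert to LiAlH4.

Step 9
Reactants: 12 [3,5-bis(benzyloxy)-4-methoxyphenyl]methanol
Product: 13 3,5-bis(benzyloxy)-4-methoxybenzaldehyde
Conditions: MnO2 (activated, excess), CH2Cl2, rt
Reagents that add atoms: none
Why: Heterogeneous MnO2 oxidation is selective for benzylic alcohols and should stop cleanly at the aldehyde.

Step 10
Reactants: 13 3,5-bis(benzyloxy)-4-methoxybenzaldehyde
Product: 15 rac-1-[3,5-bis(benzyloxy)-4-methoxyphenyl]prop-2-en-1-yl methyl carbonate, via magnesium alkoxide 14 (not isolated)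
Conditions: CH2=CHMgBr (1.1 equiv), THF, −78 to 0 °C; then ClCO2Me, 0 °C
Reagents that add atoms: vinylmagnesium bromide, C=C[Mg]Br; methyl chloroformate, COC(Cl)=O
Why: Grignard 1,2-addition creates the racemic carbinol centre and the magnesium alkoxide is acylated in the same flask, which avoids isolating the acid-sensitive 1-arylallyl alcohol; any drift to the linear cinnamyl carbonate is harmless because both isomers ionise to the same allyl complex in step 11.

Step 11
Reactants: 9 3,6-bis(benzyloxy)-2-hydroxy-4-methoxybenzaldehyde; 15 rac-1-[3,5-bis(benzyloxy)-4-methoxyphenyl]prop-2-en-1-yl methyl carbonate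
Product: 16 rac-3,6-bis(benzyloxy)-2-({1-[3,5-bis(benzyloxy)-4-methoxyphenyl]prop-2-en-1-yl}oxy)-4-methoxybenzaldehyde
Conditions: 9, NaH, THF, 0 °C; then 15, [Ir(cod)Cl]2 (2 mol %), racemic O,O'-(1,1'-binaphthyl-2,2'-diyl)-N,N-bis(1-phenylethyl)phosphoramidite (4 mol %), THF, 50 °C
Reagents that add atoms: none
Why: Iridium-catalysed allylic etherification: the carbonate ionises to a 1-arylallyl iridium complex that the sodium aryloxide attacks at the aryl-bearing terminus, the known branched selectivity of phosphoramidite–iridium catalysts with aryloxides, and the racemic ligand gives the racemic ether.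

Step 12
Reactants: 16 rac-3,6-bis(benzyloxy)-2-({1-[3,5-bis(benzyloxy)-4-methoxyphenyl]prop-2-en-1-yl}oxy)-4-methoxybenzaldehyde
Product: 18 rac-3,6-bis(benzyloxy)-2-{1-[3,5-bis(benzyloxy)-4-methoxyphenyl]-2-oxoethoxy}-4-methoxybenzaldehyde, via vicinal diol 17 (not isolated)
Conditions: OsO4 (2 mol %), NaIO4 (4 equiv), 2,6-lutidine, dioxane/H2O, rt; crude product used at once
Reagents that add atoms: osmium tetroxide, O=[Os](=O)(=O)=O; sodium periodate (reoxidant and oxygen source), [Na+].[O-]I(=O)(=O)=O
Why: Lemieux–Johnson oxidation: OsO4 dihydroxylates the terminal vinyl group, the only alkene present, and periodate cleaves the glycol, with 2,6-lutidine suppressing over-oxidation and the near-neutral medium sparing the enolisable α-aryloxy aldehyde.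

Step 13
Reactants: 18 rac-3,6-bis(benzyloxy)-2-{1-[3,5-bis(benzyloxy)-4-methoxyphenyl]-2-oxoethoxy}-4-methoxybenzaldehyde
Product: 19 rac-(2R,3S,4S)-5,8-bis(benzyloxy)-2-[3,5-bis(benzyloxy)-4-methoxyphenyl]-7-methoxychromane-3,4-diol (2,3-trans-3,4-cis)
Conditions: SmI2 (2.5 equiv, 0.1 M in THF), t-BuOH (2 equiv), THF, −78 to −20 °C, slow addition of 18 at high dilution, no HMPA; aqueous NH4Cl work-up
Reagents that add atoms: none
Why: Divalent samarium transfers one electron to the conjugated ring A aldehyde, the resulting C4 ketyl adds to the samarium-bound side-chain aldehyde, and a second electron followed by protonation gives the diol. The closest known reaction type is the SmI2-mediated intramolecular pinacol coupling of 1,6-dialdehydes to cis-cyclohexane-1,2-diols. Ring C (O1, C2, C3, C4, C4a, C8a) is closed in a 6-exo-trig mode by formation of the C3–C4 bond. The new centres C3 and C4 should be set cis by chelation of both oxygens to one samarium, and C3 trans to C2 by the existing C2 centre, whose aryl group sits pseudo-equatorial; the diastereomer outcome is not critical because all three centres are erased in step 14. The step needs chemoselectivity for cyclisation over loss of the ring A aryloxide from a C3 ketyl, over simple reduction and over intermolecular coupling; the easier reduction of the aromatic aldehyde places the first radical at C4, and low temperature, dilution, a proton source and the absence of HMPA should favour ring closure.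

Step 14
Reactants: 19 rac-(2R,3S,4S)-5,8-bis(benzyloxy)-2-[3,5-bis(benzyloxy)-4-methoxyphenyl]-7-methoxychromane-3,4-diol
Product: 21 5,8-bis(benzyloxy)-2-[3,5-bis(benzyloxy)-4-methoxyphenyl]-3-hydroxy-7-methoxy-4H-chromen-4-one, via chromane-3,4-dione 20 (not isolated)
Conditions: (COCl)2, DMSO, CH2Cl2, −78 °C; then Et3N, −78 °C to rt
Reagents that add atoms: none
Why: Swern oxidation of both secondary alcohols gives the vicinal dione without C–C cleavage, and triethylamine enolises the C3 ketone toward the doubly activated C2–H, so ring C becomes the aromatic 3-hydroxypyran-4-one.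

Step 15
Reactants: 21 5,8-bis(benzyloxy)-2-[3,5-bis(benzyloxy)-4-methoxyphenyl]-3-hydroxy-7-methoxy-4H-chromen-4-one
Product: 22 2-(3,5-dihydroxy-4-methoxyphenyl)-3,5,8-trihydroxy-7-methoxy-4H-chromen-4-one (target)
Conditions: H2 (1 atm), 10% Pd/C, THF/MeOH (degassed), rt; filtration under argon
Reagents that add atoms: none
Why: Catalytic hydrogenolysis cleaves the four aryl benzyl ethers while the aromatic pyranone and the methyl ethers are not reduced at one atmosphere of hydrogen; exclusion of air protects the 5,8-dihydroxy (hydroquinone-type) ring A.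

**Compound list**
1 | 5-hydroxyvanillin (3,4-dihydroxy-5-methoxybenzaldehyde) | COc1cc(C=O)cc(O)c1O | starting material
2 | 4-(benzyloxy)-3-hydroxy-5-methoxybenzaldehyde | COc1cc(C=O)cc(O)c1OCc1ccccc1 | intermediate
3 | 4-(benzyloxy)-3-methoxy-5-(methoxymethoxy)benzaldehyde | COCOc1cc(C=O)cc(OC)c1OCc1ccccc1 | intermediate
4 | 4-(benzyloxy)-3-methoxy-5-(methoxymethoxy)phenyl formate | COCOc1cc(OC=O)cc(OC)c1OCc1ccccc1 | intermediate (not isolated)
5 | 4-(benzyloxy)-3-methoxy-5-(methoxymethoxy)phenol | COCOc1cc(O)cc(OC)c1OCc1ccccc1 | intermediate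
6 | 2,5-bis(benzyloxy)-1-methoxy-3-(methoxymethoxy)benzene | COCOc1cc(OCc2ccccc2)cc(OC)c1OCc1ccccc1 | intermediate
7 | 2,5-bis(benzyloxy)-3-methoxyphenol | Oc1cc(OCc2ccccc2)cc(OC)c1OCc1ccccc1 | intermediate
8 | 3,6-bis(benzyloxy)-2-(hydroxymethyl)-5-methoxyphenol | Oc1c(CO)c(OCc2ccccc2)cc(OC)c1OCc1ccccc1 | intermediate (not isolated)
9 | 3,6-bis(benzyloxy)-2-hydroxy-4-methoxybenzaldehyde | O=Cc1c(O)c(OCc2ccccc2)c(OC)cc1OCc1ccccc1 | intermediate
10 | 3,5-dihydroxy-4-methoxybenzoic acid | COc1c(O)cc(C(=O)O)cc1O | starting material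
11 | benzyl 3,5-bis(benzyloxy)-4-methoxybenzoate | COc1c(OCc2ccccc2)cc(C(=O)OCc2ccccc2)cc1OCc1ccccc1 | intermediate
12 | [3,5-bis(benzyloxy)-4-methoxyphenyl]methanol | COc1c(OCc2ccccc2)cc(CO)cc1OCc1ccccc1 | intermediate
13 | 3,5-bis(benzyloxy)-4-methoxybenzaldehyde | COc1c(OCc2ccccc2)cc(C=O)cc1OCc1ccccc1 | intermediate
14 | bromomagnesium 1-[3,5-bis(benzyloxy)-4-methoxyphenyl]prop-2-en-1-olate (racemic) | C=CC(O[Mg]Br)c1cc(OCc2ccccc2)c(OC)c(OCc2ccccc2)c1 | intermediate (not isolated)
15 | rac-1-[3,5-bis(benzyloxy)-4-methoxyphenyl]prop-2-en-1-yl methyl carbonate | C=CC(OC(=O)OC)c1cc(OCc2ccccc2)c(OC)c(OCc2ccccc2)c1 | intermediate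
16 | rac-3,6-bis(benzyloxy)-2-({1-[3,5-bis(benzyloxy)-4-methoxyphenyl]prop-2-en-1-yl}oxy)-4-methoxybenzaldehyde | O=Cc1c(OCc2ccccc2)cc(OC)c(OCc2ccccc2)c1OC(C=C)c1cc(OCc2ccccc2)c(OC)c(OCc2ccccc2)c1 | intermediate
17 | 3,6-bis(benzyloxy)-2-{1-[3,5-bis(benzyloxy)-4-methoxyphenyl]-2,3-dihydroxypropoxy}-4-methoxybenzaldehyde (racemic mixture of diastereomers) | O=Cc1c(OCc2ccccc2)cc(OC)c(OCc2ccccc2)c1OC(C(O)CO)c1cc(OCc2ccccc2)c(OC)c(OCc2ccccc2)c1 | intermediate (not isolated)
18 | rac-3,6-bis(benzyloxy)-2-{1-[3,5-bis(benzyloxy)-4-methoxyphenyl]-2-oxoethoxy}-4-methoxybenzaldehyde | O=Cc1c(OCc2ccccc2)cc(OC)c(OCc2ccccc2)c1OC(C=O)c1cc(OCc2ccccc2)c(OC)c(OCc2ccccc2)c1 | intermediate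
19 | rac-(2R,3S,4S)-5,8-bis(benzyloxy)-2-[3,5-bis(benzyloxy)-4-methoxyphenyl]-7-methoxychromane-3,4-diol (racemate, one enantiomer drawn) | COc1c(OCc2ccccc2)cc(cc1OCc1ccccc1)[C@@H]1[C@H]([C@@H](O)c2c(OCc3ccccc3)cc(OC)c(OCc3ccccc3)c2O1)O | intermediate
20 | rac-5,8-bis(benzyloxy)-2-[3,5-bis(benzyloxy)-4-methoxyphenyl]-7-methoxychromane-3,4-dione | COc1c(OCc2ccccc2)cc(cc1OCc1ccccc1)C1C(=O)C(=O)c2c(OCc3ccccc3)cc(OC)c(OCc3ccccc3)c2O1 | intermediate (not isolated)
21 | 5,8-bis(benzyloxy)-2-[3,5-bis(benzyloxy)-4-methoxyphenyl]-3-hydroxy-7-methoxy-4H-chromen-4-one | COc1cc(OCc2ccccc2)c2c(=O)c(O)c(-c3cc(OCc4ccccc4)c(OC)c(OCc4ccccc4)c3)oc2c1OCc1ccccc1 | intermediate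
22 | 2-(3,5-dihydroxy-4-methoxyphenyl)-3,5,8-trihydroxy-7-methoxy-4H-chromen-4-one | COc1cc(O)c2c(=O)c(O)c(-c3cc(O)c(OC)c(O)c3)oc2c1O | target

**Step count**
Total steps: 15. Longest linear sequence: 11 steps (steps 1–6, then 11–15, from 5-hydroxyvanillin); the ring B branch is steps 7–10.

**Steps most likely to fail**

1. Step 13 (SmI2 pinacol closure). The side-chain ketyl may expel the ring A aryloxide (reductive cleavage of the C2–O bond), or the aromatic aldehyde may be reduced to the benzylic alcohol before it cyclises. The labile dialdehyde may also close by intramolecular aldol reaction to a dihydrobenzofuran before it is reduced. The fallback sets out from 16 and avoids both the dialdehyde and single-electron chemistry, so it also bypasses step 12. Wittig methylenation of the aldehyde (Ph3PCH3Br, KOtBu, THF, 0 °C) should give rac-1,4-bis(benzyloxy)-3-({1-[3,5-bis(benzyloxy)-4-methoxyphenyl]prop-2-en-1-yl}oxy)-2-ethenyl-5-methoxybenzene F2. Ring-closing metathesis with the second-generation Grubbs catalyst (CH2Cl2, 40 °C) should then form the C3=C4 bond and give rac-5,8-bis(benzyloxy)-2-[3,5-bis(benzyloxy)-4-methoxyphenyl]-7-methoxy-2H-chromene F3. Dihydroxylation (OsO4 cat., NMO, acetone/H2O) on the face opposite the C2 aryl group should deliver the 2,3-trans-3,4-cis diol, and the route is rejoined at 19.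

2. Step 11 (iridium-catalysed etherification). The hindered, hydrogen-bonded and weakly nucleophilic aryloxide of 9 may attack the allyl complex slowly. The product may also re-ionise, since its aryloxide is a good leaving group, and drift to the linear cinnamyl ether. The fallback sets out from 13 and 9 and forms the C–O bond by redox condensation instead of through a metal allyl. Addition of CH2=CHMgBr to 13 (THF, −78 °C, aqueous NH4Cl quench) should give rac-1-[3,5-bis(benzyloxy)-4-methoxyphenyl]prop-2-en-1-ol F1. A Mitsunobu reaction of F1 with the acidic phenol 9 (PPh3, DIAD, THF, 0 °C to rt) should displace the oxyphosphonium group at the carbinol carbon under neutral conditions and return to the route at 16.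

3. Step 14 (double Swern oxidation). The second oxidation may stall at ketol mixtures, and the activated sulfoxide may methylthiomethylate the new enol hydroxyl or chlorinate the electron-rich rings. The fallback sets out from 19 and oxidises in two separate stages. DDQ (dioxane, rt) should oxidise only the strongly activated C4 benzylic alcohol and give rac-(2R,3R)-5,8-bis(benzyloxy)-2-[3,5-bis(benzyloxy)-4-methoxyphenyl]-3-hydroxy-7-methoxy-2,3-dihydro-4H-chromen-4-one F4. The classical dehydrogenation of a dihydroflavonol (I2, KOAc, AcOH, 90 °C) should then introduce the C2=C3 double bond and return to the route at 21.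

**Further compounds**
F1 | step 11 | rac-1-[3,5-bis(benzyloxy)-4-methoxyphenyl]prop-2-en-1-ol | C=CC(O)c1cc(OCc2ccccc2)c(OC)c(OCc2ccccc2)c1
F2 | step 13 | rac-1,4-bis(benzyloxy)-3-({1-[3,5-bis(benzyloxy)-4-methoxyphenyl]prop-2-en-1-yl}oxy)-2-ethenyl-5-methoxybenzene | C=Cc1c(OCc2ccccc2)cc(OC)c(OCc2ccccc2)c1OC(C=C)c1cc(OCc2ccccc2)c(OC)c(OCc2ccccc2)c1
F3 | step 13 | rac-5,8-bis(benzyloxy)-2-[3,5-bis(benzyloxy)-4-methoxyphenyl]-7-methoxy-2H-chromene | COc1cc(OCc2ccccc2)c2C=CC(Oc2c1OCc1ccccc1)c1cc(OCc2ccccc2)c(OC)c(OCc2ccccc2)c1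
F4 | step 14 | rac-(2R,3R)-5,8-bis(benzyloxy)-2-[3,5-bis(benzyloxy)-4-methoxyphenyl]-3-hydroxy-7-methoxy-2,3-dihydro-4H-chromen-4-one | COc1c(OCc2ccccc2)cc(cc1OCc1ccccc1)[C@@H]1[C@H](C(=O)c2c(OCc3ccccc3)cc(OC)c(OCc3ccccc3)c2O1)O
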